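Everything rests on closing ring A last at C3–C4 (labdane numbering). The key step exploits that C4, the gem-dimethyl carbon of ring A, is bonded to C3 (α to the C2 ketone) and is linked through C5–C6–C7 to the C8 carbon of ring B, the pattern of the dimethylcyclobutyl ketone of (−)-verbenone. The precursor is therefore a bicyclo[3.1.1]heptan-2-one in which C4 is still bonded to C7 and C10 carries a β-keto ester arm. SnCl4 breaks the strained C4–C7 bond next to the C8 carbonyl and C3 captures the C4 cation, so ring A forms as the temporary ring opens; that ring has by then set C10 and C9.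

Key step: step 6

Remark: all atoms carry the labdane numbers of the target, also in the bicyclic precursors (ring A: C1–C5 and C10; ring B: C5–C10; side chain C11–C16; C17 exocyclic methylene; C18–C20 methyls). Read from the SMILES, the target is the ent-labdane (5R,9R,10R,13Z).

Remark: compounds 1, 2, 4, 12 and 23 are taken as commercial. Compounds 15–20 carry the temporary C3 ester at an enolisable centre and are handled as C3 epimers, so C3 is left undefined in their SMILES. The Z geometry drawn for 8 is the expected one and is of no consequence.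

Step 1
Reactants: 1 (1S,5S)-(−)-verbenone; 2 allylmagnesium bromide
Product: 3 4-allyl-4,6,6-trimethyl-2-(trimethylsilyloxy)bicyclo[3.1.1]hept-2-ene (allyl on the face opposite the CMe2 bridge)
Conditions: allylMgBr, CuBr·SMe2, LiCl, TMSCl, THF, −78 °C
Reagents that add atoms: chlorotrimethylsilane, C[Si](C)(C)Cl
Why: TMSCl-accelerated conjugate addition of an allylcopper reagent to the β,β-disubstituted enone (organocopper additions to verbenone are known), in which the allyl group enters C10 from the face opposite the gem-dimethyl bridge, so that C10 is set by the cyclobutane and the enolate is trapped on oxygen.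

Step 2
Reactants: 3 silyl enol ether; 4 ethyl glyoxylate
Product: 8 ethyl (2Z)-2-(4-allyl-4,6,6-trimethyl-2-oxobicyclo[3.1.1]heptan-3-ylidene)acetate, via lithium enolate 5 (not isolated), via lithium aldolate 6 (not isolated), via aldol mesylate 7 (not isolated)
Conditions: MeLi, THF, 0 °C; 4, −78 °C; MsCl, −78 to 0 °C; DBU, rt
Reagents that add atoms: none
Why: Aldol condensation: the lithium enolate can only form toward C9 because C7 is a bridgehead, it adds to the very electrophilic glyoxylate, and mesylation followed by DBU-induced E1cB elimination gives the C9=C11 alkylidene, so C9 is flat here and no stereocentre has to be controlled.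

Step 3
Reactants: 8 alkylidene keto ester
Product: 9 ethyl 2-(4-allyl-4,6,6-trimethyl-2-oxobicyclo[3.1.1]heptan-3-yl)acetate (CH2CO2Et arm syn to the CMe2 bridge and trans to allyl)
Conditions: Zn dust, AcOH, THF, rt
Reagents that add atoms: none
Why: Dissolving-metal conjugate reduction of the 4-oxo-2-enoate gives the C8 enol, which is protonated at C9 from the face opposite the gem-dimethyl bridge (the same facial bias that gives cis-pinane on hydrogenation of α-pinene), so the CH2CO2Et arm ends syn to the bridge and trans to the allyl group as C9 requires.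

Step 4
Reactants: 9 keto ester
Product: 11 ethyl 2-[4,6,6-trimethyl-2-oxo-4-(2-oxoethyl)bicyclo[3.1.1]heptan-3-yl]acetate, via ozonide 10 (not isolated)
Conditions: O3, CH2Cl2, −78 °C; PPh3, −78 °C to rt
Reagents that add atoms: ozone, [O-][O+]=O
Why: Ozonolysis of the only C=C bond with reductive work-up gives the C2 aldehyde, and neither the ketone nor the ester nor the stereocentres are touched.

Step 5
Reactants: 11 aldehyde; 12 ethyl diazoacetate
Product: 13 ethyl 4-[3-(2-ethoxy-2-oxoethyl)-4,6,6-trimethyl-2-oxobicyclo[3.1.1]heptan-4-yl]-3-oxobutanoate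
Conditions: SnCl2 (10 mol%), CH2Cl2, rt
Reagents that add atoms: none
Why: Roskamp reaction: SnCl2-catalysed addition of the diazo ester to the aldehyde followed by 1,2-hydride shift and loss of N2 gives the β-keto ester, chemoselectively at the aldehyde since the hindered C8 ketone does not react, and makes C3 a doubly activated carbon.

Step 6
Reactants: 13 bicyclic β-keto ester
Product: 15 ethyl 5-(2-ethoxy-2-oxoethyl)-1,1,4a-trimethyl-3,6-dioxodecahydronaphthalene-2-carboxylate (trans-fused; C9 arm equatorial; C3 epimers), via ring-opened ion pair 14 (not isolated)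
Conditions: SnCl4 (2.5 equiv), CH2Cl2, −40 to 0 °C; cold aq. NaHCO3
Reagents that add atoms: none
Why: Proposed new method: SnCl4 binds the C8 carbonyl, the strained cyclobutane bond C4–C7 that lies next to it ionises to a trichlorotin enolate (C7=C8) and the tertiary cation at C4 (14), and the tin-bound β-keto ester attacks this cation through C3, which makes the C3–C4 bond and ring A in a cation–enol alkylation. The closest known reaction types are the Lewis-acid opening of 4-aryl-6,6-dimethylbicyclo[3.1.1]heptan-2-ones in which a phenol oxygen captures the same kind of cation, and the SnCl4 cyclisation of alkenyl β-keto esters to 2-alkoxycarbonyl-3,3-dimethylcyclohexanones; their union in one operation, with a carbon nucleophile closing a carbocycle as the bicycle fragments, has not been shown. Ring A closes as a 6-(enolendo) attack on a trigonal cationic carbon through a chair in which the C10–C1 and C5–C4 bonds are both equatorial on ring B. The ring-fusion centres are not made here, so the trans fusion follows from C5 of verbenone and from C10 of step 1, C9 is not touched because C8 stays a tin enolate toward C7 until the quench, and the one new centre, C3, is an enolisable β-keto ester carbon that step 9 removes. The step needs C-alkylation to win over loss of a proton from the cation, over O-alkylation and over an aldol of the β-keto ester onto C8; the six-membered transition state, the reversibility under SnCl4 of chloride capture, of O-alkylation and of the aldol, and the impossibility for the C8 enolate oxygen to close on C4 without a bridgehead double bond should secure it.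

Step 7
Reactants: 15 decalindione diester
Product: 18 ethyl 5-(2-ethoxy-2-oxoethyl)-1,1,4a-trimethyl-6-methylidene-3-oxodecahydronaphthalene-2-carboxylate, via keto ester potassium enolate 16 (not isolated), via alkene potassium enolate 17 (not isolated)
Conditions: Ph3PCH3Br, KOtBu (excess), toluene, 0 to 70 °C; aq. NH4Cl
Reagents that add atoms: methyltriphenylphosphonium bromide, C[P+](c1ccccc1)(c1ccccc1)c1ccccc1.[Br-]
Why: Wittig methylenation of the hindered C8 ketone (a standard move on 8-oxo decalins of this type), chemoselective because the first equivalent of base converts the β-keto ester into its enolate 16, whose C2 carbon is no longer electrophilic, while C9 keeps its equatorial arm.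

Step 8
Reactants: 18 methylidene β-keto ester
Product: 20 ethyl 5-(2-hydroxyethyl)-1,1,4a-trimethyl-6-methylidene-3-oxodecahydronaphthalene-2-carboxylate, via sodium enolate 19 (not isolated)
Conditions: NaH (1.1 equiv), THF, 0 °C; LiAlH4, −20 to 0 °C; H2O, aq. NaOH
Reagents that add atoms: none
Why: Hydride reduction under in-flask protection: the β-keto ester is held as its sodium enolate 19, which LiAlH4 does not reduce at low temperature, so only the isolated C12 ethyl ester is reduced to the primary alcohol.

Step 9
Reactants: 20 hydroxy β-keto ester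
Product: 21 (4aR,8R,8aR)-8-(2-hydroxyethyl)-4,4,8a-trimethyl-7-methylideneoctahydronaphthalen-2(1H)-one
Conditions: LiCl, H2O, DMSO, 150 °C
Reagents that add atoms: none
Why: Krapcho dealkoxycarbonylation (chloride attack on the ethyl group, loss of CO2 and protonation of the enolate) removes the temporary C3 ester and with it the undefined C3 centre, leaving the C2 ketone.

Step 10
Reactants: 21 hydroxy ketone
Product: 22 (4aR,8R,8aR)-8-(2-iodoethyl)-4,4,8a-trimethyl-7-methylideneoctahydronaphthalen-2(1H)-one
Conditions: I2, PPh3, imidazole, CH2Cl2, 0 °C to rt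
Reagents that add atoms: iodine, II
Why: Appel iodination: the primary alcohol is activated as an oxyphosphonium ion and displaced by iodide in an SN2 step, which the ketone and the 1,1-disubstituted alkene tolerate.

Step 11
Reactants: 22 iodide; 23 4-bromofuran-2(5H)-one
Product: 25 4-{2-[(1R,4aR,8aR)-5,5,8a-trimethyl-2-methylidene-7-oxodecahydronaphthalen-1-yl]ethyl}furan-2(5H)-one, via alkylzinc iodide 24 (not isolated)
Conditions: Zn dust, LiCl, THF, 40 °C; 23, PdCl2(dppf) (5 mol%), THF, 50 °C
Reagents that add atoms: none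
Why: Negishi coupling: zinc inserts into the primary C–I bond to give a ketone-tolerant alkylzinc that couples with the vinylogous acyl bromide under palladium catalysis, and the lactone ring of the product holds C16 cis to C15, which is the 13Z geometry.

Step 12
Reactants: 25 butenolide
Product: 27 (2Z)-3-(acetoxymethyl)-5-[(1R,4aR,8aR)-5,5,8a-trimethyl-2-methylidene-7-oxodecahydronaphthalen-1-yl]pent-2-enoic acid (CNP0152461.1), via lithium hydroxy carboxylate 26 (not isolated)
Conditions: LiOH·H2O (1.05 equiv), THF/H2O, 0 °C; evaporate; Ac2O, pyridine, DMAP (cat.), CH2Cl2, 0 °C; H2O; cold 1 M HCl to pH 3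
Reagents that add atoms: lithium hydroxide, [Li+].[OH-]; acetic anhydride, CC(=O)OC(C)=O
Why: Lactone saponification followed by DMAP-catalysed O-acetylation of the primary allylic alcohol of the carboxylate salt and aqueous hydrolysis of any mixed anhydride gives the acetoxy acid, the 13Z alkene being carried over unchanged from the ring.

Compound list

1 | (1S,5S)-(−)-verbenone, (1S,5S)-4,6,6-trimethylbicyclo[3.1.1]hept-3-en-2-one | CC1=CC(=O)[C@H]2C[C@@H]1C2(C)C | starting material
2 | allylmagnesium bromide | C=CC[Mg]Br | starting material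
3 | 4-allyl-4,6,6-trimethyl-2-(trimethylsilyloxy)bicyclo[3.1.1]hept-2-ene, allyl opposite the CMe2 bridge | C=CC[C@@]1(C)C=C(O[Si](C)(C)C)[C@H]2C[C@@H]1C2(C)C | intermediate
4 | ethyl glyoxylate | O=CC(=O)OCC | starting material
5 | lithium enolate (C8–O–Li, C8=C9) of 4-allyl-4,6,6-trimethylbicyclo[3.1.1]heptan-2-one | C=CC[C@@]1(C)C=C(O[Li])[C@H]2C[C@@H]1C2(C)C | intermediate
6 | lithium aldolate, ethyl 2-(4-allyl-4,6,6-trimethyl-2-oxobicyclo[3.1.1]heptan-3-yl)-2-(lithiooxy)acetate, new bond at C9 opposite the bridge, carbinol epimers | C=CC[C@@]1(C)[C@@H](C(O[Li])C(=O)OCC)C(=O)[C@H]2C[C@@H]1C2(C)C | intermediate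
7 | aldol mesylate, ethyl 2-(4-allyl-4,6,6-trimethyl-2-oxobicyclo[3.1.1]heptan-3-yl)-2-(methylsulfonyloxy)acetate | C=CC[C@@]1(C)[C@@H](C(OS(C)(=O)=O)C(=O)OCC)C(=O)[C@H]2C[C@@H]1C2(C)C | intermediate
8 | ethyl (2Z)-2-(4-allyl-4,6,6-trimethyl-2-oxobicyclo[3.1.1]heptan-3-ylidene)acetate | C=CC[C@@]1(C)/C(=C/C(=O)OCC)C(=O)[C@H]2C[C@@H]1C2(C)C | intermediate
9 | ethyl 2-(4-allyl-4,6,6-trimethyl-2-oxobicyclo[3.1.1]heptan-3-yl)acetate, CH2CO2Et arm syn to the CMe2 bridge and trans to allyl | C=CC[C@@]1(C)[C@H](CC(=O)OCC)C(=O)[C@H]2C[C@@H]1C2(C)C | intermediate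
10 | ozonide (1,2,4-trioxolane) of the allyl group of 9, epimers at the trioxolane carbon | O1OC(C[C@@]2(C)[C@H](CC(=O)OCC)C(=O)[C@H]3C[C@@H]2C3(C)C)OC1 | intermediate
11 | ethyl 2-[4,6,6-trimethyl-2-oxo-4-(2-oxoethyl)bicyclo[3.1.1]heptan-3-yl]acetate | O=CC[C@@]1(C)[C@H](CC(=O)OCC)C(=O)[C@H]2C[C@@H]1C2(C)C | intermediate
12 | ethyl diazoacetate | [N-]=[N+]=CC(=O)OCC | starting material
13 | ethyl 4-[3-(2-ethoxy-2-oxoethyl)-4,6,6-trimethyl-2-oxobicyclo[3.1.1]heptan-4-yl]-3-oxobutanoate | CCOC(=O)CC(=O)C[C@@]1(C)[C@H](CC(=O)OCC)C(=O)[C@H]2C[C@@H]1C2(C)C | intermediate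
14 | ring-opened ion pair: cyclohexenyl trichlorotin enolate (C7=C8) carrying the tertiary cation at C4, chloride counter-ion | Cl[Sn](Cl)(Cl)OC1=CC[C@H]([C+](C)C)[C@@](C)(CC(=O)CC(=O)OCC)[C@@H]1CC(=O)OCC.[Cl-] | intermediate
15 | ethyl 5-(2-ethoxy-2-oxoethyl)-1,1,4a-trimethyl-3,6-dioxodecahydronaphthalene-2-carboxylate, trans-fused, C9 arm equatorial and cis to the C10 methyl, C3 epimers | O=C1CC[C@@H]2C(C)(C)C(C(=O)OCC)C(=O)C[C@@]2(C)[C@@H]1CC(=O)OCC | intermediate
16 | potassium enolate (C2–O–K, C2=C3) of 15 | O=C1CC[C@@H]2C(C)(C)C(C(=O)OCC)=C([O-])C[C@@]2(C)[C@@H]1CC(=O)OCC.[K+] | intermediate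
17 | potassium enolate (C2–O–K, C2=C3) of 18 | C=C1CC[C@@H]2C(C)(C)C(C(=O)OCC)=C([O-])C[C@@]2(C)[C@@H]1CC(=O)OCC.[K+] | intermediate
18 | ethyl 5-(2-ethoxy-2-oxoethyl)-1,1,4a-trimethyl-6-methylidene-3-oxodecahydronaphthalene-2-carboxylate, C3 epimers | C=C1CC[C@@H]2C(C)(C)C(C(=O)OCC)C(=O)C[C@@]2(C)[C@@H]1CC(=O)OCC | intermediate
19 | sodium enolate (C2–O–Na, C2=C3) of 18 | C=C1CC[C@@H]2C(C)(C)C(C(=O)OCC)=C([O-])C[C@@]2(C)[C@@H]1CC(=O)OCC.[Na+] | intermediate
20 | ethyl 5-(2-hydroxyethyl)-1,1,4a-trimethyl-6-methylidene-3-oxodecahydronaphthalene-2-carboxylate, C3 epimers | C=C1CC[C@@H]2C(C)(C)C(C(=O)OCC)C(=O)C[C@@]2(C)[C@@H]1CCO | intermediate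
21 | (4aR,8R,8aR)-8-(2-hydroxyethyl)-4,4,8a-trimethyl-7-methylideneoctahydronaphthalen-2(1H)-one | C=C1CC[C@@H]2C(C)(C)CC(=O)C[C@@]2(C)[C@@H]1CCO | intermediate
22 | (4aR,8R,8aR)-8-(2-iodoethyl)-4,4,8a-trimethyl-7-methylideneoctahydronaphthalen-2(1H)-one | C=C1CC[C@@H]2C(C)(C)CC(=O)C[C@@]2(C)[C@@H]1CCI | intermediate
23 | 4-bromofuran-2(5H)-one | BrC1=CC(=O)OC1 | starting material
24 | alkylzinc iodide from 22 (C12–Zn–I) | C=C1CC[C@@H]2C(C)(C)CC(=O)C[C@@]2(C)[C@@H]1CC[Zn]I | intermediate
25 | 4-{2-[(1R,4aR,8aR)-5,5,8a-trimethyl-2-methylidene-7-oxodecahydronaphthalen-1-yl]ethyl}furan-2(5H)-one | C=C1CC[C@@H]2C(C)(C)CC(=O)C[C@@]2(C)[C@@H]1CCC3=CC(=O)OC3 | intermediate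
26 | lithium (2Z)-3-(hydroxymethyl)-5-[(1R,4aR,8aR)-5,5,8a-trimethyl-2-methylidene-7-oxodecahydronaphthalen-1-yl]pent-2-enoate | C=C1CC[C@@H]2C(C)(C)CC(=O)C[C@@]2(C)[C@@H]1CC/C(=C/C(=O)[O-])CO.[Li+] | intermediate
27 | (2Z)-3-(acetoxymethyl)-5-[(1R,4aR,8aR)-5,5,8a-trimethyl-2-methylidene-7-oxodecahydronaphthalen-1-yl]pent-2-enoic acid, 16-acetoxy-2-oxo-ent-labda-8(17),13Z-dien-15-oic acid | C=C1CC[C@@H]2C(C)(C)CC(=O)C[C@@]2(C)[C@@H]1CC/C(=C/C(=O)O)COC(C)=O | target

Total step count: 12. Longest linear sequence: 12 steps, from 1 to 27.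

Steps most likely to fail

Step 6. The cation at C4 may lose a proton or undergo a hydride or methyl shift before C3 reaches it, or the β-keto ester may add to the C8 carbonyl before the cyclobutane opens. The fallback sets out from 13 and comes back at 15, and it separates the two events into reactions that are each known. 13 is first opened on its own with anhydrous HCl in CH2Cl2 at 0 °C, the classical hydrohalogenative cleavage of a pinan-2-one-type cyclobutyl ketone, to the monocyclic tertiary chloride ethyl 4-[2-(2-chloropropan-2-yl)-6-(2-ethoxy-2-oxoethyl)-1-methyl-5-oxocyclohexyl]-3-oxobutanoate F1. F1 is then ionised with ZnCl2 or SnCl4 in CH2Cl2, the known Lewis-acid tert-alkylation of a β-dicarbonyl compound by a tertiary chloride, which closes the C3–C4 bond and gives 15.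

Step 12. The carboxylate may form a mixed anhydride with Ac2O while the hydroxyl is still free, and the hydroxyl then closes the butenolide again; that material would return as 25. The fallback sets out from 25 and comes back at 27. After saponification to 26 the carboxylate is alkylated with 4-methoxybenzyl chloride in DMF to the open-chain 4-methoxybenzyl (2Z)-3-(hydroxymethyl)pent-2-enoate F2, in which no activated acyl group is present. The hydroxyl is acetylated (Ac2O, pyridine) to the 4-methoxybenzyl acetoxy ester F3, and the benzylic ester is cleaved with dilute CF3CO2H and anisole in CH2Cl2 at 0 °C to give 27.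

Step 1. The allyl nucleophile may add to the carbonyl carbon (1,2) instead of to the hindered β,β-disubstituted position. The fallback sets out from 1 and comes back at 3, and it turns this mode of failure into the route. Allylmagnesium bromide 2 is added 1,2 on purpose (THF, −78 °C), from the face opposite the bridge, to give the tertiary alcohol 2-allyl-4,6,6-trimethylbicyclo[3.1.1]hept-3-en-2-ol F4. KH and 18-crown-6 in THF then trigger the anionic oxy-Cope rearrangement, a [3,3] shift that carries the allyl group across the same face to C10 and gives the potassium enolate F5. TMSCl silylates F5 to 3.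

Further compounds

F1 | step 6 | ethyl 4-[2-(2-chloropropan-2-yl)-6-(2-ethoxy-2-oxoethyl)-1-methyl-5-oxocyclohexyl]-3-oxobutanoate, configuration at C5, C9 and C10 as in 13 | CCOC(=O)CC(=O)C[C@@]1(C)[C@H](CC(=O)OCC)C(=O)CC[C@@H]1C(C)(C)Cl
F2 | step 12 | 4-methoxybenzyl (2Z)-3-(hydroxymethyl)-5-[(1R,4aR,8aR)-5,5,8a-trimethyl-2-methylidene-7-oxodecahydronaphthalen-1-yl]pent-2-enoate | C=C1CC[C@@H]2C(C)(C)CC(=O)C[C@@]2(C)[C@@H]1CC/C(=C/C(=O)OCc3ccc(OC)cc3)CO
F3 | step 12 | 4-methoxybenzyl (2Z)-3-(acetoxymethyl)-5-[(1R,4aR,8aR)-5,5,8a-trimethyl-2-methylidene-7-oxodecahydronaphthalen-1-yl]pent-2-enoate | C=C1CC[C@@H]2C(C)(C)CC(=O)C[C@@]2(C)[C@@H]1CC/C(=C/C(=O)OCc3ccc(OC)cc3)COC(C)=O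
F4 | step 1 | 2-allyl-4,6,6-trimethylbicyclo[3.1.1]hept-3-en-2-ol, allyl opposite the CMe2 bridge | CC1=C[C@@](O)(CC=C)[C@H]2C[C@@H]1C2(C)C
F5 | step 1 | potassium enolate (C8–O–K, C8=C9) of 4-allyl-4,6,6-trimethylbicyclo[3.1.1]heptan-2-one | C=CC[C@@]1(C)C=C([O-])[C@H]2C[C@@H]1C2(C)C.[K+]
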